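The four species cannot be followed one by one from the runs: X and G were read, L and E were not. A ratio of the two read species can still be frozen. Let σ be the share of X in X plus G, in a closed flask charged with L.

| flask | L | remark | time |
|---|---|---|---|
| dawn | 0.050 M | run made earlier |  |
| spring | 0.20 M | run made earlier |  |
| flask | 0.10 M |  | 15 d |

| run | time / d | X / % | G / % |
|---|---|---|---|
| dawn | 1.25 | 31.0 | 41.4 |
| dawn | 2.50 | 35.9 | 34.5 |
| dawn | 5.00 | 36.4 | 33.2 |
| dawn | 10.0 | 36.4 | 32.8 |
| dawn | 20.0 | 36.8 | 32.7 |
| spring | 1.67 | 32.8 | 37.5 |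
| spring | 5.00 | 36.8 | 32.7 |
| spring | 8.00 | 37.1 | 32.7 |
| spring | 12.0 | 37.2 | 32.9 |
| spring | 20.0 | 36.9 | 33.6 |

(standard deviation of a reading: 0.3 percentage points)

- share of X in X plus G at 15 min
- share of X in X plus G at 8.0 h
- share of X in X plus G at 15 d

- reactions considered so far: L <-> X; X <-> G; G <-> L; X <-> E

In my reckoning, the last two readings pool to 52.8% in dawn and 52.7% in spring. The two pooled shares are close and the flask's charge lies between the charges of dawn and spring, so I take the four readings pooled as its end share S:

S = 52.7%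

Early on G leads, 41.4% against 31.0% in dawn's first reading, which looks like kinetic against thermodynamic control. Let the closing rate λ, a relaxation constant, be defined by S − σ(t) = S·exp(−λt), with σ starting from zero. Dawn's first share, 42.8%, gives:

λ = ln(S/(S − σ))/t = 1.34 d⁻¹

At 15 d: σ = 52.7%
At 8.0 h: σ = 19.0%
At 15 min: σ = 0.729%

The weak link is the zero start. Spring's first share, 46.7%, joined to dawn's by the same exponential, gives a slope of 1.17 d⁻¹ and a start share of 10.2%. Run on from that start with that slope, the share at 15 min is 10.7%, so my early figure is a band from 0.729% to 10.7%.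

The forecast gives 5% at 15 min, 20% at 8.0 h and 52.9% at 15 d, its last two figures a little above mine, and says: “At 15 min, the share is small and poorly fixed, since it depends on any direct burst to X.”

The flask gives 1.51% at 15 min, inside the band, then 19.2% at 8.0 h and 52.9% at 15 d.

    L ⇌ X (K = 5.60, k = 0.0280 h⁻¹)
    X ⇌ G (K = 0.890, k = 0.0340 h⁻¹)
    G ⇌ L (k = 0.590 h⁻¹)
    X ⇌ E (K = 0.640, k = 0.240 h⁻¹)

In the flask there is as much X as G at 2.16 d, and λ puts σ = 0.5 at 2.21 d. For the neighbour flask with 0.17 M of L, λ gives 19.0% at 8.0 h, and that flask stands at 19.2%.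

The runs are calculated with made-up constants; noise was put on by code.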